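## Structural features

The target consists of two benzene rings joined by a single ether oxygen between C6 of ring A and C1' of ring B. Ring A carries four contiguous substituents: the carboxyl group at C1, flanked by the methoxy group at C2 and the aryloxy group at C6, and a 1,3-dihydroxy-3-methylbutyl chain at C3; C4 and C5 bear hydrogen. Ring B is a 2-aryloxyphenol: the ether carbon C1' lies between the phenol carbon C2' and the hydroxymethyl-bearing carbon C6', with a methyl group at C4', so the ether linkage has three ortho substituents. The only stereocentre is the (R)-configured benzylic carbinol carbon of the side chain; its neighbours are a methylene group and then an achiral tertiary carbinol, so no relative stereochemistry arises. This benzylic alcohol is para to the ether oxygen and ortho to the methoxy group and should ionise easily in acid; in addition, the 2,6-dioxygenated benzoic acid can decarboxylate in strong acid, the carboxyl and the C6' hydroxymethyl group can close an eight-membered lactone under dehydrating conditions, and the electron-rich phenol is sensitive to oxidants. The real difficulty is the crowded diaryl ether with two differently functionalised ortho positions on ring B, together with the carboxyl wedged between two oxygens on ring A. The key step uses the fact that C2' (OH), C4' (CH3) and C6' (CH2OH) are mutually meta while C1' carries the ether oxygen. This is the pattern produced when the C1'–C2'–C3' unit of an aryloxyacetone condenses through C1' and C3' with the C6'–C5'–C4' unit of a 2,4-dioxo ester, so the ether bond can be made beforehand as an unhindered phenol alkylation.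

## Logic of the disconnections

15 ⇒ 14. No skeletal bond is cut; the C6' hydroxymethyl group is traced back to an ethyl ester, the oxidation level at which the ring-forming condensation delivers this carbon. The gain is that 14 is the direct product of the key step and that no protecting group has to be removed at the end. The forward step needs a hydride that reduces an ester but leaves a hindered carboxylate alone.

14 ⇒ 12 + 13. Ring B is cut at C1'–C6' and C3'–C4'. This removes the whole ring and leaves the ether oxygen on a simple 2-oxopropyl group, so the hindered aryl–O–aryl bond never has to be formed by coupling. The forward step must pair the aryloxymethylene carbon of 12 with the ester-flanked carbonyl of 13 and the methyl carbon with the acetyl carbonyl. It must then close the ring from the correct side and must not let the enolate attack the ring A carboxyl, which is why 12 is the free acid. The side-chain diol is carried unprotected: every operation from its introduction onwards is basic or neutral, so silyl ethers would only add protection and deprotection steps and would oblige an acid-labile phenol protecting group to be removed in their presence.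

12 ⇒ 11. The O–allyl bond of the ester is cut. The acid has to be masked while the phenol is alkylated, because a free carboxylate would compete for the alkylating agent. The forward step must unmask it without acid or hydroxide, since hydroxide or alkoxide would drive the ketone enolate onto the ester.

11 ⇒ 9 + 10. The ether bond between the C6 oxygen and the methylene of the 2-oxopropyl group is cut. The eventual diaryl ether oxygen is thus introduced by SN2 alkylation of a phenoxide with 10. The forward step needs a base strong enough for the phenol but too weak to enolise the product ketone.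

9 ⇒ 8. The allyl ester and the free C6 phenol are traced back together to a cyclic acetonide of the salicylic acid unit. One group protects the acid and one of the two ring A oxygens and differentiates the C2 and C6 oxygens from the first step onwards. The forward step is an alkoxide opening of the lactone-acetal that must tolerate the free diol.

8 ⇒ 7. The tertiary C–O bond of the side chain is cut, leading back to a 1,1-disubstituted alkene. The forward step must hydrate with Markovnikov selectivity without acid, because of the benzylic alcohol.

7 ⇒ 3 + 4. The C–C bond between the carbinol carbon and the side-chain methylene is cut, which removes the only stereocentre. The forward step must add the methallyl group of 4 to one face of the aldehyde under reagent control, through the chiral borane 5, and must spare the lactone-acetal.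

3 ⇒ 2. The O–CH3 bond at C2 is cut. The free phenol is needed one step earlier to direct the formylation, so methylation follows it. The forward step must alkylate a phenol chelated between two carbonyl groups.

2 ⇒ 1. The bond between the ring carbon and the formyl carbon is cut. In 1 the only free position ortho to the phenol is the one required, so a phenoxide-directed formylation with a one-carbon electrophile fixes the regiochemistry. The forward step must overcome the reduced nucleophilicity of a phenol that is hydrogen-bonded to the lactone carbonyl.

## Other disconnections considered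

Alternative 1: Ring A is cut at C1–C2 and C3–C4. This leads to the 4-aryloxy-2-pyrone-3-carboxylate A2, which holds C1, C6, C5, C4, the ester and ring B, and to the chiral methoxyalkyne A3, which holds C2, C3 and the side chain. In the forward key step, heating A2 with A3 should give an inverse-electron-demand Diels–Alder adduct. The alkyne carbon remote from the methoxy group bonds to pyrone C6 and the methoxy-bearing carbon bonds to pyrone C3. The bridged lactone then expels CO2 to give the benzoate A1. Ring A in A1 is tetrasubstituted, since C4 and C5 keep their hydrogens; it is not a fully substituted ring.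
- In favour: the regiochemistry follows from the polarisation of both partners, and cycloaddition of 2-pyrone-3-carboxylates with electron-rich two-carbon partners is a well-established manifold. On mechanistic precedent this alternative is stronger than the chosen plan. The crowded aryl–O bond is made by addition–elimination on a 4-substituted pyrone, which is as easy as the phenol alkylation of the chosen plan (equal on this point).
- Against: the 4-aryloxy group is a vinylogous ester donor that lowers the electron demand of the diene, so the cycloaddition may need temperatures at which the propargylic silyl ether and the hydrolytically labile ynol ether suffer. A1 is a 2,6-disubstituted methyl benzoate, a class that resists hydrolysis. A benzyl ether would have to be hydrogenolysed beside an electron-rich benzylic C–O bond, and three silyl ethers would have to be removed.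
- Comparison: on structure, this route builds the more heavily substituted ring A and leaves ring B, with its 1,2,3,5 pattern, to be made separately. On mechanism it is the better precedented. On step economy it is clearly worse: two multi-step fragments and about four operations after the key step, against one reduction in the chosen plan.

Alternative 2: Ring A is cut at C1–C2, C2–C3 and C5–C6. This leads to the diazo enone A5 (C2, C5, C4, C3 and the side chain) and the aryl ynol ether A6 (C6, C1 with its protected hydroxymethyl group, and ring B). In the forward key step, irradiation of A5 should trigger a Wolff rearrangement to a vinylketene, which adds to A6 in a [2+2] fashion. On warming, the cyclobutenone opens and the dienylketene closes in a six-electron electrocyclisation. Tautomerisation gives the phenol A4, with the hydroxyl at C2 (Danheiser benzannulation).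
- In favour: three ring bonds and the full substitution pattern of ring A are set in one operation under neutral conditions. The position of the aryloxy group meta to the new hydroxyl follows from the ynol ether polarisation. On regiochemical certainty and on convergence this alternative is better than the chosen plan.
- Against: C1 arrives as a protected hydroxymethyl group, so a PMB cleavage and two oxidations are needed next to an electron-rich benzylic ether and a catechol ether. The C2 phenol, flanked on both sides, still has to be methylated. Ynol ethers of a 2,6-disubstituted phenol are laborious to make and less nucleophilic than alkyl ynol ethers. Debenzylation and desilylation follow.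
- Comparison: on structure, it constructs ring A from two elaborate halves, whereas the chosen plan constructs ring B from two trivial three-carbon pieces. On mechanism, the pericyclic cascade is at least as well founded as the double aldol. On step economy it is worse, with at least seven operations after the key step and a diazo ketone to prepare.

Alternative 3: The C6–O ether bond and the C1–carboxyl bond are cut. This leads to the ortho-silylaryl triflate A8, the ring B phenol A9 and CO2. In the forward key step, KF with 18-crown-6 under CO2 should generate the C1–C6 aryne. The potassium phenoxide of A9 should add at C6, remote from the methoxy group, because the inductive effect of the methoxy group places the developing negative charge at C1. The aryl anion at C1 is then trapped by CO2 to give the acid A7; no ring is closed.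
- In favour: this is the most direct assembly of the target. It makes the hindered ether and the carboxyl, at the correct oxidation level, in one step, with regiochemistry governed by a well-understood substituent effect. On directness of the key step it is better than the chosen plan.
- Against: three-component trapping of arynes with CO2 is established mainly for nitrogen nucleophiles. A hindered 2,6-disubstituted phenoxide is a weak nucleophile and is itself carbonated reversibly by CO2. Protonation of the aryl anion would give the ether without the carboxyl, and the substrate offers no handle to bias that competition. Fluoride also threatens the silyl ethers of the side chain. A8, with a regiodefined silyl/triflate pair and the chiral chain, is a long fragment synthesis, and three deprotections including a hydrogenolysis follow.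
- Comparison: on structure, it attacks the crowded ether bond directly, whereas the chosen plan avoids it. On mechanism, both plans carry an unproven element: anion partitioning here, and regiochemistry and reactivity of the condensation in the chosen plan. On step economy the key step itself is better, but the overall sequence is longer because of the precursors and protecting groups.

Key step: step 8

Assumption: 5-hydroxy-2,2-dimethyl-4H-1,3-benzodioxin-4-one (1) is taken as a catalogue compound; if it is not, it is one step from 2,6-dihydroxybenzoic acid and acetone under trifluoroacetic anhydride.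

## Route

Step 1
Reactants: 1 5-hydroxy-2,2-dimethyl-4H-1,3-benzodioxin-4-one
Product: 2 5-hydroxy-2,2-dimethyl-4-oxo-4H-1,3-benzodioxine-6-carbaldehyde
Conditions: MgCl2, Et3N, (CH2O)n, MeCN, reflux; 1 M HCl
Reagents that add atoms: paraformaldehyde (formaldehyde), C=O
Why: Magnesium-mediated ortho-formylation of a phenol (Casnati–Skattebøl): the magnesium phenoxide directs hydroxymethylation to its only free ortho carbon, C6, which is also para to the ring oxygen, and a second formaldehyde oxidises the benzylic alkoxide by hydride transfer. The lactone-acetal is inert to MgCl2/Et3N.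

Step 2
Reactants: 2 5-hydroxy-2,2-dimethyl-4-oxo-4H-1,3-benzodioxine-6-carbaldehyde
Product: 3 5-methoxy-2,2-dimethyl-4-oxo-4H-1,3-benzodioxine-6-carbaldehyde
Conditions: MeI, K2CO3, DMF, rt to 40 °C
Reagents that add atoms: iodomethane, CI
Why: Williamson O-methylation of the chelated phenoxide; carbonate in DMF provides no nucleophile able to open the benzodioxinone.

Step 3
Reactants: 3 5-methoxy-2,2-dimethyl-4-oxo-4H-1,3-benzodioxine-6-carbaldehyde; 4 2-methylallylmagnesium chloride
Product: 7 6-[(1R)-1-hydroxy-3-methylbut-3-en-1-yl]-5-methoxy-2,2-dimethyl-4H-1,3-benzodioxin-4-one, via (+)-B-(2-methylallyl)diisopinocampheylborane 5 (not isolated), via diisopinocampheylborinate ester 6 (not isolated)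
Conditions: (+)-Ipc2BOMe [from (−)-α-pinene], 4, Et2O, 0 °C to rt; then 3, −78 °C; NaBO3·4H2O, THF/H2O, rt
Reagents that add atoms: none
Why: Brown allylboration: 4 transfers its methallyl group to boron to give 5, which adds to the aldehyde through a closed chair (Zimmerman–Traxler) transition state. The reagent derived from (−)-α-pinene attacks the Re face of aryl aldehydes and so should set the (R)-carbinol centre. Perborate oxidation of borinate 6 releases 7 under conditions mild enough to leave the lactone-acetal closed.

Step 4
Reactants: 7 6-[(1R)-1-hydroxy-3-methylbut-3-en-1-yl]-5-methoxy-2,2-dimethyl-4H-1,3-benzodioxin-4-one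
Product: 8 6-[(1R)-1,3-dihydroxy-3-methylbutyl]-5-methoxy-2,2-dimethyl-4H-1,3-benzodioxin-4-one
Conditions: Co(acac)2 (cat.), PhSiH3, O2 (1 atm), THF, rt; aq. Na2S2O3
Reagents that add atoms: dioxygen, O=O
Why: Mukaiyama hydration: hydrogen-atom transfer from a cobalt hydride to the 1,1-disubstituted alkene gives the tertiary radical, which is trapped by O2 and reduced to the tertiary alcohol. Markovnikov selectivity is inherent, no acid is involved, and the stereocentre is not touched.

Step 5
Reactants: 8 6-[(1R)-1,3-dihydroxy-3-methylbutyl]-5-methoxy-2,2-dimethyl-4H-1,3-benzodioxin-4-one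
Product: 9 prop-2-en-1-yl 3-[(1R)-1,3-dihydroxy-3-methylbutyl]-6-hydroxy-2-methoxybenzoate
Conditions: allyl alcohol (excess), NaH, THF, 0 °C to rt; aq. NH4Cl
Reagents that add atoms: allyl alcohol, C=CCO
Why: Alkoxide transesterification of a salicylate acetonide: allyloxide adds to the lactone carbonyl, acetone is expelled and the C6 phenoxide is released, so the ester and the phenol are unmasked and differentiated in one operation. Excess allyl alcohol outcompetes the substrate hydroxyls.

Step 6
Reactants: 9 prop-2-en-1-yl 3-[(1R)-1,3-dihydroxy-3-methylbutyl]-6-hydroxy-2-methoxybenzoate; 10 chloroacetone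
Product: 11 prop-2-en-1-yl 3-[(1R)-1,3-dihydroxy-3-methylbutyl]-2-methoxy-6-(2-oxopropoxy)benzoate
Conditions: K2CO3, KI (cat.), DMF, rt
Reagents that add atoms: none
Why: Williamson etherification (SN2 with iodide catalysis) of the phenoxide with the α-chloro ketone. Carbonate deprotonates only the phenol, so the aliphatic hydroxyls stay unalkylated and the product ketone is not enolised towards closure on the allyl ester.

Step 7
Reactants: 11 prop-2-en-1-yl 3-[(1R)-1,3-dihydroxy-3-methylbutyl]-2-methoxy-6-(2-oxopropoxy)benzoate
Product: 12 3-[(1R)-1,3-dihydroxy-3-methylbutyl]-2-methoxy-6-(2-oxopropoxy)benzoic acid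
Conditions: Pd(PPh3)4 (cat.), morpholine, THF, rt; aq. citric acid, 0 °C
Reagents that add atoms: none
Why: Tsuji–Trost deallylation: zerovalent palladium ionises the allyl ester and morpholine captures the π-allyl complex. The neutral conditions leave the ketone, the benzylic alcohol and the tertiary alcohol untouched.

Step 8
Reactants: 12 3-[(1R)-1,3-dihydroxy-3-methylbutyl]-2-methoxy-6-(2-oxopropoxy)benzoic acid; 13 ethyl 2,4-dioxopentanoate
Product: 14 3-[(1R)-1,3-dihydroxy-3-methylbutyl]-6-[2-(ethoxycarbonyl)-6-hydroxy-4-methylphenoxy]-2-methoxybenzoic acid
Conditions: 13 (3 equiv), NaOEt (5 equiv), EtOH, 0 °C; slow addition of 12; 60 °C; AcOH to pH 4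
Reagents that add atoms: none
Why: Ethoxide converts 12 into its carboxylate and 13 into its sodium enolate; the ketone enolate at the aryloxy-bearing methylene adds to the ester-flanked carbonyl of 13 (bond C1'–C6') and E1cB loss of water gives an enedione. The methyl enolate of the aryloxy ketone then adds to the acetyl carbonyl (bond C3'–C4') in a 6-(enolendo)-exo-trig aldol closure, the only ring formed; a second dehydration and tautomerisation of the cyclohexadienone give the phenoxide, whose oxygen is the former ketone oxygen. The closest known reaction type is the base-mediated cyclocondensation of a methyl ketone with a 2,4-dioxo ester to a 3-hydroxy-5-methylbenzoate, including the self-condensation of acetopyruvate esters, in which an activated methylene pairs with the keto-ester carbonyl and the methyl group with the acetyl carbonyl exactly as required here. No stereocentre is formed, and the benzylic carbinol cannot epimerise under alkoxide. The pairing is secured by the higher acidity of the aryloxymethylene (inductive effect of the aryloxy group and sodium chelation) and by the higher electrophilicity of the carbonyl beside the ester; the aldol additions are reversible and only aromatisation is irreversible. The direction of ring closure is a further requirement, since closure of the acetyl methyl onto the aryloxy ketone carbonyl would give the 5-hydroxy-3-methyl isomer; it should be disfavoured because that carbonyl is a conjugated, α-aryloxy enone carbonyl while the acetyl group is an isolated ketone. The ring A carboxylate cannot be attacked by the enolate, so no benzofuranone can form; holding 13 fully as its enolate suppresses its self-condensation, and the free hydroxyls are spectators in ethanol.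

Step 9
Reactants: 14 3-[(1R)-1,3-dihydroxy-3-methylbutyl]-6-[2-(ethoxycarbonyl)-6-hydroxy-4-methylphenoxy]-2-methoxybenzoic acid
Product: 15 3-[(1R)-1,3-dihydroxy-3-methylbutyl]-6-[2-hydroxy-6-(hydroxymethyl)-4-methylphenoxy]-2-methoxybenzoic acid
Conditions: LiBH4 (excess), THF, 0 to 40 °C; aq. NH4Cl, then citric acid to pH 4, 0 °C
Reagents that add atoms: none
Why: Chemoselective ester reduction with LiBH4: the first equivalents of hydride turn the acid, the phenol and the alcohols into lithium salts, and the 2,6-disubstituted lithium carboxylate is inert while the aryl ethyl ester is reduced to the hydroxymethyl group. The cold, weakly acidic work-up avoids ionisation of the benzylic alcohol and lactonisation.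

## Compound list

1 | 5-hydroxy-2,2-dimethyl-4H-1,3-benzodioxin-4-one | CC1(C)Oc2cccc(O)c2C(=O)O1 | starting material
2 | 5-hydroxy-2,2-dimethyl-4-oxo-4H-1,3-benzodioxine-6-carbaldehyde | CC1(C)Oc2ccc(C=O)c(O)c2C(=O)O1 | intermediate
3 | 5-methoxy-2,2-dimethyl-4-oxo-4H-1,3-benzodioxine-6-carbaldehyde | CC1(C)Oc2ccc(C=O)c(OC)c2C(=O)O1 | intermediate
4 | 2-methylallylmagnesium chloride (THF solution) | C=C(C)C[Mg]Cl | starting material
5 | (+)-B-(2-methylallyl)diisopinocampheylborane, both isopinocampheyl groups from (−)-α-pinene | C=C(C)CB([C@H]1C[C@H]2C[C@@H]([C@@H]1C)C2(C)C)[C@H]1C[C@H]2C[C@@H]([C@@H]1C)C2(C)C | intermediate (not isolated)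
6 | diisopinocampheylborinate ester of 7 (boron on the (R)-carbinol oxygen) | CC1(C)Oc2ccc([C@H](OB([C@H]3C[C@H]4C[C@@H]([C@@H]3C)C4(C)C)[C@H]3C[C@H]4C[C@@H]([C@@H]3C)C4(C)C)CC(C)=C)c(OC)c2C(=O)O1 | intermediate (not isolated)
7 | 6-[(1R)-1-hydroxy-3-methylbut-3-en-1-yl]-5-methoxy-2,2-dimethyl-4H-1,3-benzodioxin-4-one | CC1(C)Oc2ccc([C@H](O)CC(C)=C)c(OC)c2C(=O)O1 | intermediate
8 | 6-[(1R)-1,3-dihydroxy-3-methylbutyl]-5-methoxy-2,2-dimethyl-4H-1,3-benzodioxin-4-one | CC1(C)Oc2ccc([C@H](O)CC(C)(C)O)c(OC)c2C(=O)O1 | intermediate
9 | prop-2-en-1-yl 3-[(1R)-1,3-dihydroxy-3-methylbutyl]-6-hydroxy-2-methoxybenzoate | C=CCOC(=O)c1c(O)ccc([C@H](O)CC(C)(C)O)c1OC | intermediate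
10 | chloroacetone | CC(=O)CCl | starting material
11 | prop-2-en-1-yl 3-[(1R)-1,3-dihydroxy-3-methylbutyl]-2-methoxy-6-(2-oxopropoxy)benzoate | C=CCOC(=O)c1c(OCC(C)=O)ccc([C@H](O)CC(C)(C)O)c1OC | intermediate
12 | 3-[(1R)-1,3-dihydroxy-3-methylbutyl]-2-methoxy-6-(2-oxopropoxy)benzoic acid | COc1c([C@H](O)CC(C)(C)O)ccc(OCC(C)=O)c1C(=O)O | intermediate
13 | ethyl 2,4-dioxopentanoate | CCOC(=O)C(=O)CC(C)=O | starting material
14 | 3-[(1R)-1,3-dihydroxy-3-methylbutyl]-6-[2-(ethoxycarbonyl)-6-hydroxy-4-methylphenoxy]-2-methoxybenzoic acid | COc1c([C@H](O)CC(C)(C)O)ccc(Oc2c(O)cc(C)cc2C(=O)OCC)c1C(=O)O | intermediate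
15 | 3-[(1R)-1,3-dihydroxy-3-methylbutyl]-6-[2-hydroxy-6-(hydroxymethyl)-4-methylphenoxy]-2-methoxybenzoic acid | COc1c([C@H](O)CC(C)(C)O)ccc(Oc2c(O)cc(C)cc2CO)c1C(=O)O | target

## Step count and least certain steps

Total step count: 9. Longest linear sequence: 9 steps (1 to 15).

Step 8 (key step). The reaction type is known for simple methyl ketones, but an unsymmetrical aryloxy ketone has no direct precedent in it. Four things may go wrong:
- The cross-condensation may be slow, because under alkoxide the dioxo ester exists as a poorly electrophilic enolate.
- The ketone may undergo self-aldol condensation instead.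
- The pairing may be reversed (methyl carbon with the keto-ester carbonyl), or the ring may close from the other side, giving isomeric phenols.
- Ethoxide may cleave 13.

The fallback gives up ring construction and makes the diaryl ether by nucleophilic aromatic substitution. It sets out from 9 and comes back at 15. The phenoxide of 9 (K2CO3, DMF, 80 °C) displaces fluoride from the aldehyde-activated fluoroarene 3-(allyloxy)-2-fluoro-5-methylbenzaldehyde F1, which would be prepared separately. This gives the diaryl ether aldehyde prop-2-en-1-yl 6-[2-(allyloxy)-6-formyl-4-methylphenoxy]-3-[(1R)-1,3-dihydroxy-3-methylbutyl]-2-methoxybenzoate F2. NaBH4 in MeOH/THF reduces the aldehyde to the benzylic alcohol F3. Pd(PPh3)4 with morpholine then removes the allyl ester and the allyl ether together and gives 15.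

Step 1. Hydroxymethylation may be sluggish, because the magnesium phenoxide is chelated by the lactone carbonyl and the ring is electron-poor; over-reaction to diarylmethanes is possible on forcing. The fallback installs the carbon by sigmatropic rearrangement, from 1 back to 2. O-Allylation (allyl bromide, K2CO3, acetone) gives 5-(allyloxy)-2,2-dimethyl-4H-1,3-benzodioxin-4-one F4. Claisen rearrangement in N,N-diethylaniline at 180 °C moves the allyl group to the only free ortho position and gives the 6-allyl phenol F5. RuHCl(CO)(PPh3)3 in toluene isomerises the alkene into conjugation to give the 6-(prop-1-enyl) phenol F6. Lemieux–Johnson cleavage (OsO4 cat., NaIO4) gives 2.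

Step 3. Facial selectivity may be eroded by the ortho-methoxy group and residual magnesium salts, and the lactone-acetal may open partly during the oxidative work-up. The fallback sets the stereocentre by catalytic ketone reduction, from 3 back to 8. Zinc-mediated Barbier addition of 3-chloro-2-methylpropene (Zn, aq. NH4Cl/THF) gives the racemic homoallylic alcohol F7. Hydration as in step 4 gives the racemic diol F8. MnO2 in CH2Cl2 oxidises only the benzylic alcohol to the β-hydroxy ketone F9. Noyori transfer hydrogenation with RuCl[(R,R)-TsDPEN](p-cymene) and HCO2H/Et3N, the catalyst antipode that reduces aryl ketones to (R)-carbinols, gives 8.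

Step 9. Reduction may stall because the polylithium salt is poorly soluble in THF, or acyloxyborohydride species may begin to reduce the carboxyl group. The fallback masks the acid as a hindered ester before reduction, from 14 back to 15. Allyl bromide with KHCO3 in DMF esterifies only the carboxylate and gives the allyl ester F10. i-Bu2AlH in THF at −78 °C reduces the less hindered ethyl ester in preference to the 2,6-disubstituted allyl benzoate and gives the benzylic alcohol F11. Pd(PPh3)4 with morpholine gives 15.

## Further compounds

F1 | step 8 | 3-(allyloxy)-2-fluoro-5-methylbenzaldehyde | C=CCOc1cc(C)cc(C=O)c1F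
F2 | step 8 | prop-2-en-1-yl 6-[2-(allyloxy)-6-formyl-4-methylphenoxy]-3-[(1R)-1,3-dihydroxy-3-methylbutyl]-2-methoxybenzoate | C=CCOC(=O)c1c(Oc2c(OCC=C)cc(C)cc2C=O)ccc([C@H](O)CC(C)(C)O)c1OC
F3 | step 8 | prop-2-en-1-yl 6-[2-(allyloxy)-6-(hydroxymethyl)-4-methylphenoxy]-3-[(1R)-1,3-dihydroxy-3-methylbutyl]-2-methoxybenzoate | C=CCOC(=O)c1c(Oc2c(OCC=C)cc(C)cc2CO)ccc([C@H](O)CC(C)(C)O)c1OC
F4 | step 1 | 5-(allyloxy)-2,2-dimethyl-4H-1,3-benzodioxin-4-one | CC1(C)Oc2cccc(OCC=C)c2C(=O)O1
F5 | step 1 | 5-hydroxy-2,2-dimethyl-6-(prop-2-en-1-yl)-4H-1,3-benzodioxin-4-one | CC1(C)Oc2ccc(CC=C)c(O)c2C(=O)O1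
F6 | step 1 | 5-hydroxy-2,2-dimethyl-6-[(E)-prop-1-en-1-yl]-4H-1,3-benzodioxin-4-one | CC1(C)Oc2ccc(/C=C/C)c(O)c2C(=O)O1
F7 | step 3 | racemic 6-(1-hydroxy-3-methylbut-3-en-1-yl)-5-methoxy-2,2-dimethyl-4H-1,3-benzodioxin-4-one | CC1(C)Oc2ccc(C(O)CC(C)=C)c(OC)c2C(=O)O1
F8 | step 3 | racemic 6-(1,3-dihydroxy-3-methylbutyl)-5-methoxy-2,2-dimethyl-4H-1,3-benzodioxin-4-one | CC1(C)Oc2ccc(C(O)CC(C)(C)O)c(OC)c2C(=O)O1
F9 | step 3 | 6-(3-hydroxy-3-methylbutanoyl)-5-methoxy-2,2-dimethyl-4H-1,3-benzodioxin-4-one | CC1(C)Oc2ccc(C(=O)CC(C)(C)O)c(OC)c2C(=O)O1
F10 | step 9 | prop-2-en-1-yl 3-[(1R)-1,3-dihydroxy-3-methylbutyl]-6-[2-(ethoxycarbonyl)-6-hydroxy-4-methylphenoxy]-2-methoxybenzoate | C=CCOC(=O)c1c(Oc2c(O)cc(C)cc2C(=O)OCC)ccc([C@H](O)CC(C)(C)O)c1OC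
F11 | step 9 | prop-2-en-1-yl 3-[(1R)-1,3-dihydroxy-3-methylbutyl]-6-[2-hydroxy-6-(hydroxymethyl)-4-methylphenoxy]-2-methoxybenzoate | C=CCOC(=O)c1c(Oc2c(O)cc(C)cc2CO)ccc([C@H](O)CC(C)(C)O)c1OC
A1 | alternative 1 | methyl 6-{2-(benzyloxy)-6-[(tert-butyldimethylsilyloxy)methyl]-4-methylphenoxy}-3-[(1R)-1-(tert-butyldimethylsilyloxy)-3-methyl-3-(triethylsilyloxy)butyl]-2-methoxybenzoate | COc1c([C@H](O[Si](C)(C)C(C)(C)C)CC(C)(C)O[Si](CC)(CC)CC)ccc(Oc2c(OCc3ccccc3)cc(C)cc2CO[Si](C)(C)C(C)(C)C)c1C(=O)OC
A2 | alternative 1 | methyl 4-{2-(benzyloxy)-6-[(tert-butyldimethylsilyloxy)methyl]-4-methylphenoxy}-2-oxo-2H-pyran-3-carboxylate | COC(=O)C1=C(Oc2c(OCc3ccccc3)cc(C)cc2CO[Si](C)(C)C(C)(C)C)C=COC1=O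
A3 | alternative 1 | tert-butyl{[(3R)-1-methoxy-5-methyl-5-(triethylsilyloxy)hex-1-yn-3-yl]oxy}dimethylsilane | COC#C[C@H](O[Si](C)(C)C(C)(C)C)CC(C)(C)O[Si](CC)(CC)CC
A4 | alternative 2 | 3-{2-(benzyloxy)-6-[(tert-butyldimethylsilyloxy)methyl]-4-methylphenoxy}-6-[(1R)-1-(tert-butyldimethylsilyloxy)-3-methyl-3-(triethylsilyloxy)butyl]-2-[(4-methoxybenzyloxy)methyl]phenol | Oc1c([C@H](O[Si](C)(C)C(C)(C)C)CC(C)(C)O[Si](CC)(CC)CC)ccc(Oc2c(OCc3ccccc3)cc(C)cc2CO[Si](C)(C)C(C)(C)C)c1COCc1ccc(OC)cc1
A5 | alternative 2 | (3E,5R)-5-(tert-butyldimethylsilyloxy)-1-diazo-7-methyl-7-(triethylsilyloxy)oct-3-en-2-one | [N-]=[N+]=CC(=O)/C=C/[C@H](O[Si](C)(C)C(C)(C)C)CC(C)(C)O[Si](CC)(CC)CC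
A6 | alternative 2 | 1-(benzyloxy)-3-[(tert-butyldimethylsilyloxy)methyl]-2-{[3-(4-methoxybenzyloxy)prop-1-yn-1-yl]oxy}-5-methylbenzene | COc1ccc(COCC#COc2c(OCc3ccccc3)cc(C)cc2CO[Si](C)(C)C(C)(C)C)cc1
A7 | alternative 3 | 6-{2-(benzyloxy)-6-[(tert-butyldimethylsilyloxy)methyl]-4-methylphenoxy}-3-[(1R)-1-(tert-butyldimethylsilyloxy)-3-methyl-3-(triethylsilyloxy)butyl]-2-methoxybenzoic acid | COc1c([C@H](O[Si](C)(C)C(C)(C)C)CC(C)(C)O[Si](CC)(CC)CC)ccc(Oc2c(OCc3ccccc3)cc(C)cc2CO[Si](C)(C)C(C)(C)C)c1C(=O)O
A8 | alternative 3 | 4-[(1R)-1-(tert-butyldimethylsilyloxy)-3-methyl-3-(triethylsilyloxy)butyl]-3-methoxy-2-(trimethylsilyl)phenyl trifluoromethanesulfonate | COc1c([C@H](O[Si](C)(C)C(C)(C)C)CC(C)(C)O[Si](CC)(CC)CC)ccc(OS(=O)(=O)C(F)(F)F)c1[Si](C)(C)C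
A9 | alternative 3 | 2-(benzyloxy)-6-[(tert-butyldimethylsilyloxy)methyl]-4-methylphenol | Cc1cc(OCc2ccccc2)c(O)c(CO[Si](C)(C)C(C)(C)C)c1
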